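Ring B is cut out of the flavone as a benzoate and built from two small pieces. Ring B (C1'–C6') carries four contiguous oxygens on C2'–C5', and only the C3' oxygen is a free hydroxyl, flanked by the C2' and C4' methoxy groups; a cyclobutenone ring expansion delivers exactly this pattern. A squarate-derived 4-chloro-2,3-dimethoxycyclobutenone is cross-coupled with an α-stannyl β-methoxyacrylate, and the coupled product opens and recloses in the same flask, forming C6'–C1' and C3'–C2' and turning the cyclobutenone carbonyl into the C3' hydroxyl. Aroylation of a phloroacetophenone methyl ether and cyclodehydration then add rings A and C.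

Key step: step 5

Assumption: the target has no stereocentre and no stereogenic axis, so "single enantiomer" sets no stereochemical task; the racemic centres of the cyclobutenones are destroyed when ring B becomes aromatic.

Step 1
Reactants: 1 dimethyl squarate
Product: 2 4-hydroxy-2,3-dimethoxycyclobut-2-en-1-one (racemic)
Conditions: LiAlH(OtBu)3 (1.05 equiv), THF, −78 °C; cold aq. Rochelle salt work-up, no acid
Reagents that add atoms: none
Why: Chemoselective 1,2-hydride reduction of one of the two equivalent squarate carbonyls by a bulky alkoxyaluminium hydride should stop at the mono-adduct, because the remaining carbonyl is a deactivated vinylogous ester; the new stereocentre forms racemic and is removed in step 5.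

Step 2
Reactants: 2 4-hydroxy-2,3-dimethoxycyclobut-2-en-1-one
Product: 3 4-chloro-2,3-dimethoxycyclobut-2-en-1-one (racemic)
Conditions: 1-chloro-N,N,2-trimethylprop-1-en-1-amine (1.1 equiv), CH2Cl2, 0 °C; concentrate cold, use at once without chromatography
Reagents that add atoms: 1-chloro-N,N,2-trimethylprop-1-en-1-amine, CC(C)=C(Cl)N(C)C
Why: Deoxychlorination of an alcohol with an α-chloroenamine runs under acid-free conditions (O-activation, then chloride return at C4, which keeps the conjugated β-methoxy enone), so the acid-triggered collapse of 2 to a semisquarate is avoided and the only by-product is a neutral amide that can be carried into the coupling.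

Step 3
Reactants: 4 methyl (E)-3-methoxyacrylate
Product: 6 methyl (Z)-2-bromo-3-methoxyacrylate, via methyl 2,3-dibromo-3-methoxypropanoate 5 (not isolated)
Conditions: Br2 (1.0 equiv), CH2Cl2, 0 °C; then Et3N (1.5 equiv), 0 °C to rt
Reagents that add atoms: bromine, BrBr
Why: Bromination–dehydrobromination: bromine adds across the enol ether double bond and base then removes the acidic α-hydrogen with loss of the oxygen-activated β-bromide, giving the α-bromo acrylate as the more stable Z isomer (methoxy anti to the ester).

Step 4
Reactants: 6 methyl (Z)-2-bromo-3-methoxyacrylate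
Product: 7 methyl (Z)-3-methoxy-2-(tributylstannyl)acrylate
Conditions: (Bu3Sn)2 (1.3 equiv), Pd(PPh3)4 (5 mol %), toluene, 100 °C; Et3N-deactivated silica
Reagents that add atoms: hexabutylditin, CCCC[Sn](CCCC)(CCCC)[Sn](CCCC)(CCCC)CCCC
Why: Palladium-catalysed stannylation of an alkenyl bromide with a distannane (oxidative addition, Sn–Sn transmetalation, C–Sn reductive elimination) should proceed with retention of alkene geometry, as it does for cyclic α-bromo-β-alkoxy enoates.

Step 5
Reactants: 3 4-chloro-2,3-dimethoxycyclobut-2-en-1-one, 7 methyl (Z)-3-methoxy-2-(tributylstannyl)acrylate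
Product: 11 methyl 3-hydroxy-2,4,5-trimethoxybenzoate, via 4-alkenylcyclobutenone 8 (not isolated), via dienylketene 9 (not isolated), via cyclohexadienone 10 (not isolated)
Conditions: Pd2(dba)3 (2.5 mol %), tri(2-furyl)phosphine (10 mol %), CuI (10 mol %), 1,4-dioxane, 3 added slowly to catalyst and 7 (1.2 equiv) at 50 °C, then 100 °C
Reagents that add atoms: none
Why: Pd(0) ionises the allylic C4–Cl bond of 3 to an η3-oxocyclobutenyl palladium chloride, copper-assisted transmetalation delivers the acrylate α-carbon of 7, and reductive elimination at the CH terminus forms C6'–C1' in 8 (Stille coupling). On heating, the C1–C4 σ-bond of 8 opens in a conrotatory 4π process to dienylketene 9, and a thermal disrotatory 6π electrocyclisation joins the ketene carbon to the enol ether carbon (C3'–C2'), closing the six-membered ring B as dienone 10, which enolises irreversibly to phenol 11. The closest known reaction type is the palladium-catalysed coupling of 4-chlorocyclobutenones with alkenylstannanes followed by thermal ring expansion of the 4-alkenylcyclobutenone to a phenol. No stereocentre survives: the racemic centre of 3 and the transient sp3 C2' of 10 both end as aromatic carbons, and the enol ether geometry is erased in the same way. The step needs coupling at C4 and not at the methoxy-bearing allyl terminus C2 (which would lead to the 2,5,6-trimethoxy isomer), and it needs the alkenyl group to turn inward on ring opening; the first is secured because C4 is the unsubstituted, less hindered terminus and coupling there keeps the β-methoxy enone, the second because ring opening is reversible and only the inward dienylketene is drained by cyclisation. Connectivity then puts the former carbonyl oxygen on C3' between the enol ether methoxy (C2') and one squarate methoxy (C4'), with the other squarate methoxy on C5' and the ester on C1'.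

Step 6
Reactants: 11 methyl 3-hydroxy-2,4,5-trimethoxybenzoate
Product: 12 methyl 3-(benzyloxy)-2,4,5-trimethoxybenzoate
Conditions: BnBr (1.2 equiv), K2CO3 (2 equiv), DMF, 50 °C
Reagents that add atoms: benzyl bromide, BrCc1ccccc1
Why: Williamson ether synthesis: the phenoxide, although flanked by two methoxy groups, should be alkylated cleanly by the unhindered, SN2-active benzyl bromide, and the methyl ester is inert to carbonate in DMF.

Step 7
Reactants: 12 methyl 3-(benzyloxy)-2,4,5-trimethoxybenzoate
Product: 13 3-(benzyloxy)-2,4,5-trimethoxybenzoic acid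
Conditions: LiOH·H2O (3 equiv), THF–MeOH–H2O, 50 °C; then 1 M HCl to pH 2–3
Reagents that add atoms: lithium hydroxide, [Li+].[OH-]
Why: Saponification (acyl–oxygen ester hydrolysis) of the methyl ester; benzyl and methyl aryl ethers are stable to aqueous hydroxide.

Step 8
Reactants: 13 3-(benzyloxy)-2,4,5-trimethoxybenzoic acid, 14 2,6-dihydroxy-4-methoxyacetophenone
Product: 16 1-[3-(benzyloxy)-2,4,5-trimethoxyphenyl]-3-(2,6-dihydroxy-4-methoxyphenyl)propane-1,3-dione, via aroyl chloride 15 (not isolated)
Conditions: 13, (COCl)2, cat. DMF, CH2Cl2, 0 °C to rt, evaporate; then add to 14 + LiHMDS (4.2 equiv), THF, −78 °C to rt; aq. NH4Cl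
Reagents that add atoms: none
Why: Crossed Claisen-type C-acylation: the acid chloride should acylate the ketone enolate carbon of the trilithiated acetophenone, which is more nucleophilic than the two lithium phenoxides, giving the β-diketone directly, while the fourth equivalent of base deprotonates the product and blocks a second acylation.

Step 9
Reactants: 16 1-[3-(benzyloxy)-2,4,5-trimethoxyphenyl]-3-(2,6-dihydroxy-4-methoxyphenyl)propane-1,3-dione
Product: 17 3'-(benzyloxy)-5-hydroxy-7,2',4',5'-tetramethoxyflavone
Conditions: AcOH, cat. H2SO4 (0.5 vol %), 80 °C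
Reagents that add atoms: none
Why: Acid-catalysed cyclodehydration of an o-hydroxyaryl β-diketone (the ring-closing stage of the Baker–Venkataraman flavone synthesis): either of the two equivalent phenols adds to the B-ring ketone and loss of water gives the pyranone, leaving the other phenol as the chelated 5-OH.

Step 10
Reactants: 17 3'-(benzyloxy)-5-hydroxy-7,2',4',5'-tetramethoxyflavone
Product: 18 5,3'-dihydroxy-7,2',4',5'-tetramethoxyflavone
Conditions: H2 (1 atm), 10% Pd/C, EtOAc–MeOH, rt
Reagents that add atoms: none
Why: Catalytic hydrogenolysis of the benzyl aryl ether should free the C3' hydroxyl while the chromone C2–C3 double bond and the aryl methyl ethers stay untouched at 1 atm and room temperature.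

Compound list
1 | dimethyl squarate (3,4-dimethoxycyclobut-3-ene-1,2-dione) | COC1=C(OC)C(=O)C1=O | starting material
2 | 4-hydroxy-2,3-dimethoxycyclobut-2-en-1-one (racemic) | COC1=C(OC)C(O)C1=O | intermediate
3 | 4-chloro-2,3-dimethoxycyclobut-2-en-1-one (racemic) | COC1=C(OC)C(Cl)C1=O | intermediate
4 | methyl (E)-3-methoxyacrylate | CO/C=C/C(=O)OC | starting material
5 | methyl 2,3-dibromo-3-methoxypropanoate (racemic mixture of diastereomers) | COC(Br)C(Br)C(=O)OC | intermediate (not isolated)
6 | methyl (Z)-2-bromo-3-methoxyacrylate | CO/C=C(\Br)C(=O)OC | intermediate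
7 | methyl (Z)-3-methoxy-2-(tributylstannyl)acrylate | CO/C=C(\[Sn](CCCC)(CCCC)CCCC)C(=O)OC | intermediate
8 | methyl (E)-2-(2,3-dimethoxy-4-oxocyclobut-2-en-1-yl)-3-methoxyacrylate (racemic) | CO/C=C(\C1C(OC)=C(OC)C1=O)C(=O)OC | intermediate (not isolated)
9 | methyl (3E)-4,5-dimethoxy-2-[(E)-methoxymethylidene]-6-oxohexa-3,5-dienoate (dienylketene, acrylate carbon and ketene carbon cis across C3=C4) | O=C=C(OC)/C(OC)=C\C(C(=O)OC)=C/OC | intermediate (not isolated)
10 | methyl 3,4,6-trimethoxy-5-oxocyclohexa-1,3-diene-1-carboxylate (racemic) | COC(=O)C1=CC(OC)=C(OC)C(=O)C1OC | intermediate (not isolated)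
11 | methyl 3-hydroxy-2,4,5-trimethoxybenzoate | COC(=O)c1cc(OC)c(OC)c(O)c1OC | intermediate
12 | methyl 3-(benzyloxy)-2,4,5-trimethoxybenzoate | COC(=O)c1cc(OC)c(OC)c(OCc2ccccc2)c1OC | intermediate
13 | 3-(benzyloxy)-2,4,5-trimethoxybenzoic acid | OC(=O)c1cc(OC)c(OC)c(OCc2ccccc2)c1OC | intermediate
14 | 2,6-dihydroxy-4-methoxyacetophenone | CC(=O)c1c(O)cc(OC)cc1O | starting material
15 | 3-(benzyloxy)-2,4,5-trimethoxybenzoyl chloride | ClC(=O)c1cc(OC)c(OC)c(OCc2ccccc2)c1OC | intermediate (not isolated)
16 | 1-[3-(benzyloxy)-2,4,5-trimethoxyphenyl]-3-(2,6-dihydroxy-4-methoxyphenyl)propane-1,3-dione | COc1cc(O)c(C(=O)CC(=O)c2cc(OC)c(OC)c(OCc3ccccc3)c2OC)c(O)c1 | intermediate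
17 | 3'-(benzyloxy)-5-hydroxy-7,2',4',5'-tetramethoxyflavone | COc1cc(O)c2c(=O)cc(-c3cc(OC)c(OC)c(OCc4ccccc4)c3OC)oc2c1 | intermediate
18 | 5,3'-dihydroxy-7,2',4',5'-tetramethoxyflavone | COc1cc(O)c2c(=O)cc(-c3cc(OC)c(OC)c(O)c3OC)oc2c1 | target

Total steps: 10. Longest linear sequence: 8 steps (1 → 2 → 3 → 11 → 12 → 13 → 16 → 17 → 18; the branch from 4 is equally long).

Steps most likely to fail

Step 5. Transfer of the hindered, electron-poor acrylate α-carbon from tin to palladium may be slower than decay of the oxocyclobutenyl–palladium species (loss of chloromethane) and than protodestannylation, so that little coupled material reaches the ring expansion. The fallback gives up ring construction for classical arene substitution; it uses none of compounds 1–12, sets out from commercial 2,6-dimethoxyphenol F1 and comes back to the route at acid 13. O-Benzylation (BnBr, K2CO3, DMF) should give 2-(benzyloxy)-1,3-dimethoxybenzene F2. Vilsmeier–Haack formylation (POCl3, DMF, 80 °C) should enter ortho to one methoxy and para to the other, giving 3-(benzyloxy)-2,4-dimethoxybenzaldehyde F3. Bromination (NBS, MeCN, rt) at the position para to the C2 methoxy and meta to the formyl group should give 3-(benzyloxy)-5-bromo-2,4-dimethoxybenzaldehyde F4. Copper-catalysed methoxylation (NaOMe, cat. CuBr, MeOH–DMF, 100 °C) should give 3-(benzyloxy)-2,4,5-trimethoxybenzaldehyde F5, and Pinnick oxidation (NaClO2, NaH2PO4, 2-methyl-2-butene, t-BuOH–H2O) should give 13, after which steps 8–10 follow unchanged.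

Step 2. The C4–Cl bond sits on a doubly oxygenated allyl system and may ionise during formation or concentration, with loss of chloromethane or hydrolysis, so that the chloride does not survive to the coupling. The fallback replaces the leaving group; it sets out from 2 and comes back at 11. Acetylation (Ac2O, pyridine, cat. DMAP, CH2Cl2, 0 °C) should give 2,3-dimethoxy-4-oxocyclobut-2-en-1-yl acetate F6, which tolerates isolation and is ionised only by Pd(0). Stille coupling of this allylic acetate with 7 (Pd2(dba)3, tri(2-furyl)phosphine, LiCl, DMF, 50 °C, then 100 °C) should pass through the same intermediates 8, 9 and 10 to 11.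

Step 8. O-Acylation of the phenoxides, double acylation at the enolate carbon, or incomplete polyanion formation through poor solubility may divert the acid chloride. The fallback is the two-stage Baker–Venkataraman sequence; it sets out from 13 and 14 and comes back at 16. Steglich esterification (EDC·HCl, DMAP, CH2Cl2, rt; one equivalent of 13) should acylate the non-chelated hydroxyl and stop at the mono-ester 2-acetyl-3-hydroxy-5-methoxyphenyl 3-(benzyloxy)-2,4,5-trimethoxybenzoate F7, since the remaining hydroxyl is hydrogen-bonded to the ketone. Base-induced O-to-C acyl shift (KOH, pyridine, 50 °C) should then give 16.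

Further compounds
F1 | step 5 | 2,6-dimethoxyphenol (commercial starting material of the fallback) | COc1cccc(OC)c1O
F2 | step 5 | 2-(benzyloxy)-1,3-dimethoxybenzene | COc1cccc(OC)c1OCc1ccccc1
F3 | step 5 | 3-(benzyloxy)-2,4-dimethoxybenzaldehyde | COc1ccc(C=O)c(OC)c1OCc1ccccc1
F4 | step 5 | 3-(benzyloxy)-5-bromo-2,4-dimethoxybenzaldehyde | COc1c(Br)cc(C=O)c(OC)c1OCc1ccccc1
F5 | step 5 | 3-(benzyloxy)-2,4,5-trimethoxybenzaldehyde | COc1cc(C=O)c(OC)c(OCc2ccccc2)c1OC
F6 | step 2 | 2,3-dimethoxy-4-oxocyclobut-2-en-1-yl acetate (racemic) | CC(=O)OC1C(OC)=C(OC)C1=O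
F7 | step 8 | 2-acetyl-3-hydroxy-5-methoxyphenyl 3-(benzyloxy)-2,4,5-trimethoxybenzoate | CC(=O)c1c(O)cc(OC)cc1OC(=O)c1cc(OC)c(OC)c(OCc2ccccc2)c1OC
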